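The data were generated by integration with made-up constants; scatter was added.

Saturday's run, with 5 equiv of coupling partner, ended in a tail: the shortfall of target (its readings count the solid product too) fell from 12.5% at 3.00 d to 1.60% at 5.00 d. I read that as the decay of what stood dissolved, pseudo-first-order in the partner, with a decay time of 0.973 d.

| setting | Sunday's | Saturday's | flask |
|---|---|---|---|
| solid substrate | 0.30 M | 0.30 M | 0.30 M |
| coupling partner | 2.5 equiv | 5 equiv | 2.50 equiv |
| remark | the very flask that is asked about, followed so far | run made earlier |  |
| time |  |  | 8.0 d |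

Sunday's run (percent of the solid substrate charged)

| time / h | target / % | solid product / % |
|---|---|---|
| 2.00 | 0 | 0 |
| 6.00 | 2.2 | 0.3 |
| 10.0 | 6.2 | 1.5 |
| 15.0 | 7.4 | 0 |
| 25.0 | 19.4 | 0 |
| 30.0 | 21.9 | 0.3 |
| 40.0 | 32.1 | 0 |

Saturday's run (percent of the solid substrate charged)

| time / d | target / % | solid product / % |
|---|---|---|
| 1.25 | 32.9 | 0.4 |
| 2.50 | 74.1 | 40.1 |
| 3.00 | 87.5 | 49.9 |
| 5.00 | 98.4 | 62.0 |
| 6.00 | 101.1 | 62.0 |
| 8.00 | 99.1 | 63.2 |

(standard deviation of a reading: 1 percentage point)

- the target and solid product together standing at 8.0 d, as a percentage of the solid substrate charged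
- concentration of dissolved substrate in solution at 8.0 d, in percent of saturation

Sunday's flask has 2.50 equiv. I took off one equivalent for what the substrate consumes, and so reckoned with 4.00 equiv on Saturday against 1.50 equiv on Sunday. So I stretched the decay time to 2.59 d. This tail lifetime, the time in which dissolved substrate falls by a factor e once the solid stops feeding it, is what I carried forward.

Sunday's target climbed on a line, a fraction 0.207 d⁻¹ of the charge, from 10.0 h to 40.0 h. I joined line and tail smoothly, which in my reckoning puts the shortfall at slope times lifetime, 53.8%, at 2.23 d. The 2.22 lifetimes up to 8.0 d then leave 5.84%.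

The weak link was that joining moment, since the line may bend. I moved it to 3.00 d: the shortfall on the line there is smaller, 37.9%, and 1.93 lifetimes follow, which leaves 5.51%. Moving the join shifted the remainder by 0.31 percentage points, so I committed to 94.5%.

The forecast said 95% (91% to 98%) and 11% of saturation (5% to 20%), holding that “dissolution and reaction share control”.

The flask gave 94.6%, with dissolved substrate at 13.6% of saturation.

    solid substrate ⇌ dissolved substrate, rate k1*(cs1 - [dissolved substrate]) while solid is left; crystals form when [dissolved substrate] > cs1 (solubility = 0.120 M, k = 0.0580 h⁻¹)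
    solid product ⇌ target, rate k2*(cs2 - [target]) while solid is left; crystals form when [target] > cs2 (solubility = 0.110 M, k = 4.70 h⁻¹)
    coupling partner → decomposed reagent (k = 0.00470 h⁻¹)
    dissolved substrate + coupling partner → target (k = 0.0770 M⁻¹ h⁻¹)

At 4.00 d Sunday's flask held solid substrate 0% and dissolved substrate 24.9% of the charge, and 2.59 d carries that to 5.31% at 8.0 d, where 5.44% stood. For the neighbour read at 5.00 d, the same lifetime gives 16.9%, and that flask holds 15.2%.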